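The cyclohexanone ring is doubly dissonant: the ring C=O carbon is bonded to the gem-dimethyl carbon, and the ring CH2 β to that carbonyl is bonded to the C(OH)Me carbon, so ketone and carbinol are 1,4-related on both arcs. Both links are made in one radical [3+3] annulation. The precursor is an open-chain β,γ-unsaturated methyl ketone carrying the isopropenyl group, the future ring CH stereocentre and the (R)-linalool-derived side chain. Hydrogen-atom transfer gives the tertiary radical, cyclopropanone acts as an acyl–alkyl 1,3-relay, and the relayed primary radical closes onto the methyl ketone, which sets the tertiary carbinol. Linalool's prenyl terminus maps onto the ring CH and gem-dimethyl carbons.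

Key step: step 6

Remark: cyclopropanone ethyl hemiacetal (1-ethoxycyclopropan-1-ol) is taken as a purchased reagent; in solution it equilibrates with free cyclopropanone and ethanol.

Step 1
Reactants: 1 (R)-(−)-linalool
Product: 3 (R)-3,7-dimethyloct-6-ene-1,3-diol, via alkylborane 2 (not isolated)
Conditions: 9-BBN (2.2 equiv), THF, 0 °C to rt; then NaOH, H2O2, 0 °C
Reagents that add atoms: hydrogen peroxide (OO)
Why: Anti-Markovnikov hydroboration with bulky 9-BBN should take the monosubstituted vinyl group and leave the trisubstituted alkene, and oxidation with retention gives the primary alcohol; the linalool carbinol centre is untouched and becomes the side-chain C(OH)Me centre.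

Step 2
Reactants: 3 (R)-3,7-dimethyloct-6-ene-1,3-diol
Product: 4 (3R)-1,3-bis[(tert-butyldimethylsilyl)oxy]-3,7-dimethyloct-6-ene
Conditions: TBSOTf (2.5 equiv), 2,6-lutidine, CH2Cl2, −78 to 0 °C
Reagents that add atoms: tert-butyldimethylsilyl triflate (CC(C)(C)[Si](C)(C)OS(=O)(=O)C(F)(F)F)
Why: Silyl triflate with a hindered pyridine base silylates primary and tertiary hydroxyl alike, which removes both O–H groups before the copper, palladium and radical steps.

Step 3
Reactants: 4 (3R)-1,3-bis[(tert-butyldimethylsilyl)oxy]-3,7-dimethyloct-6-ene; 5 allyl diethyl phosphate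
Product: 6 diethyl (2E,6R)-6,8-bis[(tert-butyldimethylsilyl)oxy]-6-methyloct-2-en-1-yl phosphate
Conditions: second-generation Ru–NHC isopropoxybenzylidene metathesis catalyst (5 mol %), 5 (3 equiv), CH2Cl2, 40 °C
Reagents that add atoms: none
Why: Olefin cross-metathesis of the prenyl-type trisubstituted alkene with a terminal alkene is driven by loss of isobutene and should give the E-disubstituted allylic phosphate needed for SN2′ substitution.

Step 4
Reactants: 6 diethyl (2E,6R)-6,8-bis[(tert-butyldimethylsilyl)oxy]-6-methyloct-2-en-1-yl phosphate; 7 isopropenylboronic acid pinacol ester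
Product: 8 (3R,6S)-1,3-bis[(tert-butyldimethylsilyl)oxy]-6-ethenyl-3,7-dimethyloct-7-ene
Conditions: CuCl (5 mol %), chiral sulfonate-bearing imidazolinium salt (NHC precursor, 5.5 mol %), NaOMe (1.5 equiv), THF, 22 °C
Reagents that add atoms: none
Why: Copper-catalysed enantioselective allylic substitution (SN2′) with an alkenylboron reagent puts the isopropenyl group on the γ-carbon; the chiral NHC–copper catalyst alone sets the new CH centre (6S, the future ring CH), since the carbinol centre is too remote to interfere.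

Step 5
Reactants: 8 (3R,6S)-1,3-bis[(tert-butyldimethylsilyl)oxy]-6-ethenyl-3,7-dimethyloct-7-ene
Product: 9 (3R,6R)-6,8-bis[(tert-butyldimethylsilyl)oxy]-6-methyl-3-(prop-1-en-2-yl)octan-2-one
Conditions: PdCl2 (10 mol %), CuCl (30 mol %), O2 (1 atm), DMF/H2O 7:1, rt
Reagents that add atoms: water (O)
Why: Tsuji–Wacker oxidation hydrates the monosubstituted vinyl group in the Markovnikov sense to the methyl ketone and should spare the 1,1-disubstituted isopropenyl group, and the near-neutral medium keeps the α-CH configuration.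

Step 6
Reactants: 9 (3R,6R)-6,8-bis[(tert-butyldimethylsilyl)oxy]-6-methyl-3-(prop-1-en-2-yl)octan-2-one; 10 1-ethoxycyclopropan-1-ol (cyclopropanone ethyl hemiacetal)
Product: 11 (3R,4S)-3-[(3R)-3,5-bis[(tert-butyldimethylsilyl)oxy]-3-methylpentyl]-4-hydroxy-2,2,4-trimethylcyclohexan-1-one
Conditions: Fe(acac)3 (30 mol %), Ph(i-PrO)SiH2 (2 equiv, slow addition), 10 (4 equiv), THF, 40 °C; aq. NH4Cl
Reagents that add atoms: none
Why: Proposed new method: Iron hydride transfers a hydrogen atom to the isopropenyl CH2 of 9 (Mukaiyama-type MHAT) and gives the tertiary radical at the future gem-dimethyl carbon; this adds to the strained C=O of cyclopropanone (released from 10), and the cyclopropyloxy radical opens at once by β-scission, so the new ketone carbon is bonded to the quaternary carbon and the radical sits on the distal CH2. That primary radical adds 6-exo-trig to the methyl ketone C=O, which closes the cyclohexanone ring, and the alkoxy radical is reduced and protonated by the ethanol set free from 10. The closest known reaction types are the MHAT radical conjugate addition/aldol annulations, the HAT-initiated alkene–ketone radical cyclisations and Dowd–Beckwith addition/β-scission at ketone carbonyls; new is the intermolecular use of cyclopropanone as a 1,3 acyl–alkyl relay. The one new stereocentre, C(OH)Me, should form in a chair transition state with the side chain on the adjacent CH equatorial and the ketone methyl equatorial, because an axial methyl would clash 1,3-diaxially with the axial methyl of the gem-dimethyl group; this puts OH axial and cis to the side chain. The step needs the tertiary radical to attack the small strained carbonyl faster than it is reduced (excess 10, slow silane addition), and it needs the α-CH of 9 to keep its configuration, which the neutral medium and the absence of any other alkene or free hydroxyl support.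

Step 7
Reactants: 11 (3R,4S)-3-[(3R)-3,5-bis[(tert-butyldimethylsilyl)oxy]-3-methylpentyl]-4-hydroxy-2,2,4-trimethylcyclohexan-1-one
Product: 12 (3R,4S)-3-[(3R)-3,5-dihydroxy-3-methylpentyl]-4-hydroxy-2,2,4-trimethylcyclohexan-1-one
Conditions: HF·pyridine, THF/pyridine, 0 °C to rt
Reagents that add atoms: none
Why: Fluoride-driven desilylation should cleave the primary and the tertiary silyl ether, and the tertiary alcohols and the γ-hydroxy ketone tolerate buffered HF.

Step 8
Reactants: 12 (3R,4S)-3-[(3R)-3,5-dihydroxy-3-methylpentyl]-4-hydroxy-2,2,4-trimethylcyclohexan-1-one; 13 7-hydroxycoumarin (umbelliferone)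
Product: 14 7-{[(3R)-3-hydroxy-5-[(1R,2S)-2-hydroxy-2,6,6-trimethyl-5-oxocyclohexyl]-3-methylpentyl]oxy}-2H-chromen-2-one
Conditions: PPh3, DIAD, THF, 0 °C to rt
Reagents that add atoms: none
Why: In the Mitsunobu etherification the acidic phenol (pKa about 8) should be alkylated only by the activated primary alcohol, because the two tertiary alcohols are too hindered to react; no stereocentre is involved.

Compound list
1 | (R)-(−)-linalool | CC(C)=CCC[C@@](C)(O)C=C | starting material
2 | 9-[(3S)-3-hydroxy-3,7-dimethyloct-6-en-1-yl]-9-borabicyclo[3.3.1]nonane | CC(C)=CCC[C@@](C)(O)CCB1C2CCCC1CCC2 | intermediate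
3 | (R)-3,7-dimethyloct-6-ene-1,3-diol | CC(C)=CCC[C@@](C)(O)CCO | intermediate
4 | (3R)-1,3-bis[(tert-butyldimethylsilyl)oxy]-3,7-dimethyloct-6-ene | CC(C)=CCC[C@@](C)(O[Si](C)(C)C(C)(C)C)CCO[Si](C)(C)C(C)(C)C | intermediate
5 | allyl diethyl phosphate | C=CCOP(=O)(OCC)OCC | starting material
6 | diethyl (2E,6R)-6,8-bis[(tert-butyldimethylsilyl)oxy]-6-methyloct-2-en-1-yl phosphate | CCOP(=O)(OCC)OC/C=C/CC[C@@](C)(O[Si](C)(C)C(C)(C)C)CCO[Si](C)(C)C(C)(C)C | intermediate
7 | isopropenylboronic acid pinacol ester | CC(=C)B1OC(C)(C)C(C)(C)O1 | starting material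
8 | (3R,6S)-1,3-bis[(tert-butyldimethylsilyl)oxy]-6-ethenyl-3,7-dimethyloct-7-ene | C=C[C@@H](C(C)=C)CC[C@@](C)(O[Si](C)(C)C(C)(C)C)CCO[Si](C)(C)C(C)(C)C | intermediate
9 | (3R,6R)-6,8-bis[(tert-butyldimethylsilyl)oxy]-6-methyl-3-(prop-1-en-2-yl)octan-2-one | CC(=O)[C@@H](C(C)=C)CC[C@@](C)(O[Si](C)(C)C(C)(C)C)CCO[Si](C)(C)C(C)(C)C | intermediate
10 | 1-ethoxycyclopropan-1-ol | CCOC1(O)CC1 | starting material
11 | (3R,4S)-3-[(3R)-3,5-bis[(tert-butyldimethylsilyl)oxy]-3-methylpentyl]-4-hydroxy-2,2,4-trimethylcyclohexan-1-one | CC1(C)C(=O)CC[C@](C)(O)[C@@H]1CC[C@@](C)(O[Si](C)(C)C(C)(C)C)CCO[Si](C)(C)C(C)(C)C | intermediate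
12 | (3R,4S)-3-[(3R)-3,5-dihydroxy-3-methylpentyl]-4-hydroxy-2,2,4-trimethylcyclohexan-1-one | CC1(C)C(=O)CC[C@](C)(O)[C@@H]1CC[C@@](C)(O)CCO | intermediate
13 | 7-hydroxycoumarin (umbelliferone) | Oc1ccc2ccc(=O)oc2c1 | starting material
14 | 7-{[(3R)-3-hydroxy-5-[(1R,2S)-2-hydroxy-2,6,6-trimethyl-5-oxocyclohexyl]-3-methylpentyl]oxy}-2H-chromen-2-one | CC1(C)C(=O)CC[C@](C)(O)[C@@H]1CC[C@@](C)(O)CCOc1ccc2ccc(=O)oc2c1 | target

Total step count: 8. Longest linear sequence: 8 steps.

Steps most likely to fail

Step 6 (proposed new method). The tertiary radical may be reduced to the isopropyl group before it adds to the cyclopropanone carbonyl. The hemiacetal may be consumed by iron(III) oxidation. The relayed primary radical may be quenched, or may abstract the α-hydrogen, before it closes onto the ketone. A reversible 1,2-acyl shift of the β-keto radical could erode the α-CH configuration. The fallback uses known chemistry; it sets out from 9 and comes back at 11. Branch-selective cobalt/chromium-mediated hydrogen-atom-transfer addition of the isopropenyl group to acrolein (Nozaki–Hiyama-type capture of the tertiary radical) gives the vinyl carbinol F1 as a mixture of carbinol epimers, which does not matter. Hydroboration–oxidation of the vinyl group with 9-BBN gives the diol F2. Iodine, triphenylphosphine and imidazole convert the primary hydroxyl into the iodide F3. A SmI2/HMPA Barbier cyclisation onto the methyl ketone closes the ring to the diol F4 through the same chair arrangement, and periodinane oxidation of the secondary alcohol gives 11.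

Step 4. Enantiofacial selectivity may be poor, and direct SN2 substitution may compete to give the linear diene. The fallback sets out from 4 and comes back at 9, so it also bypasses steps 3 and 5. It forms a C–B bond first and introduces the acetyl group by a stereoretentive 1,2-metallate shift. Allylic oxidation of the E-methyl group with SeO2/t-BuOOH gives the allylic alcohol F5, and methyl chloroformate/pyridine gives the carbonate F6. Copper-catalysed enantioselective SN2′ borylation with B2pin2 and a chiral bisphosphine gives the α-chiral allylboronate F7, in which the isopropenyl group arises by allylic transposition. Addition of (1-ethoxyvinyl)lithium followed by I2/NaOMe (Zweifel olefination, retention at carbon) gives the enol ether F8, and dilute acid hydrolysis gives 9.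

Step 3. Turnover at the trisubstituted alkene may be slow, the allyl phosphate may homodimerise, and E/Z mixtures may form. The fallback sets out from 4 and comes back at 6. Ozonolysis with a PPh3 work-up gives the aldehyde F9. Horner–Wadsworth–Emmons olefination with triethyl phosphonoacetate gives the E-enoate F10. DIBAL-H reduction gives the allylic alcohol F11, and diethyl chlorophosphate/DMAP gives 6.

Further compounds
F1 | step 6 | (3R,6R)-6,8-bis[(tert-butyldimethylsilyl)oxy]-3-(3-hydroxy-2-methylpent-4-en-2-yl)-6-methyloctan-2-one | CC(=O)[C@@H](C(C)(C)C(O)C=C)CC[C@@](C)(O[Si](C)(C)C(C)(C)C)CCO[Si](C)(C)C(C)(C)C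
F2 | step 6 | (3R,6R)-6,8-bis[(tert-butyldimethylsilyl)oxy]-3-(3,5-dihydroxy-2-methylpentan-2-yl)-6-methyloctan-2-one | CC(=O)[C@@H](C(C)(C)C(O)CCO)CC[C@@](C)(O[Si](C)(C)C(C)(C)C)CCO[Si](C)(C)C(C)(C)C
F3 | step 6 | (3R,6R)-6,8-bis[(tert-butyldimethylsilyl)oxy]-3-(3-hydroxy-5-iodo-2-methylpentan-2-yl)-6-methyloctan-2-one | CC(=O)[C@@H](C(C)(C)C(O)CCI)CC[C@@](C)(O[Si](C)(C)C(C)(C)C)CCO[Si](C)(C)C(C)(C)C
F4 | step 6 | (1S,2R)-2-[(3R)-3,5-bis[(tert-butyldimethylsilyl)oxy]-3-methylpentyl]-1,3,3-trimethylcyclohexane-1,4-diol | CC1(C)C(O)CC[C@](C)(O)[C@@H]1CC[C@@](C)(O[Si](C)(C)C(C)(C)C)CCO[Si](C)(C)C(C)(C)C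
F5 | step 4 | (2E,6R)-6,8-bis[(tert-butyldimethylsilyl)oxy]-2,6-dimethyloct-2-en-1-ol | OC/C(C)=C/CC[C@@](C)(O[Si](C)(C)C(C)(C)C)CCO[Si](C)(C)C(C)(C)C
F6 | step 4 | (2E,6R)-6,8-bis[(tert-butyldimethylsilyl)oxy]-2,6-dimethyloct-2-en-1-yl methyl carbonate | COC(=O)OC/C(C)=C/CC[C@@](C)(O[Si](C)(C)C(C)(C)C)CCO[Si](C)(C)C(C)(C)C
F7 | step 4 | 2-[(3R,6R)-6,8-bis[(tert-butyldimethylsilyl)oxy]-2,6-dimethyloct-1-en-3-yl]-4,4,5,5-tetramethyl-1,3,2-dioxaborolane | CC1(C)OB(OC1(C)C)[C@@H](C(C)=C)CC[C@@](C)(O[Si](C)(C)C(C)(C)C)CCO[Si](C)(C)C(C)(C)C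
F8 | step 4 | (3R,6R)-6,8-bis[(tert-butyldimethylsilyl)oxy]-2-ethoxy-6-methyl-3-(prop-1-en-2-yl)oct-1-ene | CCOC(=C)[C@@H](C(C)=C)CC[C@@](C)(O[Si](C)(C)C(C)(C)C)CCO[Si](C)(C)C(C)(C)C
F9 | step 3 | (4R)-4,6-bis[(tert-butyldimethylsilyl)oxy]-4-methylhexanal | O=CCC[C@@](C)(O[Si](C)(C)C(C)(C)C)CCO[Si](C)(C)C(C)(C)C
F10 | step 3 | ethyl (2E,6R)-6,8-bis[(tert-butyldimethylsilyl)oxy]-6-methyloct-2-enoate | CCOC(=O)/C=C/CC[C@@](C)(O[Si](C)(C)C(C)(C)C)CCO[Si](C)(C)C(C)(C)C
F11 | step 3 | (2E,6R)-6,8-bis[(tert-butyldimethylsilyl)oxy]-6-methyloct-2-en-1-ol | OC/C=C/CC[C@@](C)(O[Si](C)(C)C(C)(C)C)CCO[Si](C)(C)C(C)(C)C
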